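At early times the epsilon flask lays down single product on a straight line. Its molar rate reads 1.17 mM min⁻¹ over the first 3.00 min and 1.36 mM min⁻¹ over 12.0 min, the same within the scatter, while starting material falls to 85.3%.

the same everywhere: gas 14 mM (held)
- beta: starting material 0.025 M; temperature −25 °C; run made earlier
- epsilon: starting material 0.10 M; temperature 0 °C; run made earlier
- south-east: starting material 0.050 M; temperature −20 °C; time 30 min
- west: starting material 0.050 M; temperature 20 °C; time 30 min
- east: starting material 0.050 M; at −20 °C until 20 min, from then on at 20 °C; time 30 min
- south-west: starting material 0.050 M; temperature 0 °C; time 30 min

- beta (time / min: single product / %, starting material / %): 8.00: 8.2, 90.7; 15.0: 24.4, 75.8; 25.0: 41.6, 57.9; 30.0: 47.5, 49.2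
- epsilon (time / min: single product / %, starting material / %): 3.00: 3.5, 96.1; 6.00: 8.7, 93.4; 10.0: 13.1, 87.5; 12.0: 16.3, 85.3

(each reading ± 1 percentage point)

- which flask leads in amount of single product, in percent of the starting material charged ("all alike" within 1.5 percentage points) (south-east / west / east / south-west / all alike)
- how much single product is there at the end, in percent of the starting material charged: south-east
- how much single product is there at the end, in percent of the starting material charged: west
- how much single product is there at the end, in percent of the starting material charged: east
- how much single product is there at the end, in percent of the starting material charged: south-west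

- the analysis behind the earlier runs scatters by 1 percentage point, standard deviation
- at the start none of the gas is in solution

Such a line, zero order in starting material in the usual term, reads as gas entering at a steady pace. Call this pace the feed rate, the concentration of single product that the entering gas can pay for each minute, read from epsilon:

feed rate = 1.36 mM min⁻¹

The beta flask, between 8.00 min and 15.0 min, makes 0.579 mM min⁻¹, slower than the feed; beta is both colder than epsilon and charged with less starting material, so these two runs cannot separate the two settings.

The bound from above assumes that the gas enters at the same pace at each temperature. On the new charge it gives:

ceiling = feed rate × time / charge = 81.5%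

The bounds from below come from the two runs. South-west shares epsilon's temperature and has less starting material to take up the gas, so its percentage should keep at least epsilon's first-order pace, 0.0148 min⁻¹:

south-west floor = 35.9%

South-east is warmer than beta and holds more starting material, so it should keep at least beta's molar yield:

south-east floor = 23.8%

West, warmer still, should stand above the south-west floor and lead. This reckoning goes no further by hand, and the brackets stay wide.

The forecast, “Taking first order with negative dependence”, gives 45% for south-east, 26% for west, 39% for east and 35% for south-west, with south-east leading. Its south-east lies inside the bracket; its south-west lies just under the floor, and its west lies under that floor too.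

The flasks give 46.8% in south-east, 71.2% in west, 62.0% in east and 64.8% in south-west, so west leads.

    reagent + single product → double product (k = 0.00855 M⁻¹ s⁻¹, Ea = 42.0 kJ mol⁻¹)
    reagent + double product ⇌ tris adduct (K = 45.5 M⁻¹, k = 0.0934 M⁻¹ s⁻¹, Ea = 38.0 kJ mol⁻¹, ΔH = 13.0 kJ mol⁻¹)
    reagent → decomposition product (k = 2.05 × 10⁻⁶ s⁻¹, Ea = 80.0 kJ mol⁻¹)
    gas ⇌ reagent, rate k4*(csat - [reagent]) (kL = 0.00160 s⁻¹)
    starting material + reagent → single product (k = 0.100 M⁻¹ s⁻¹, Ea = 50.0 kJ mol⁻¹)
    (constants at −20 °C)

West holds 71.2% mainly because of the hour of its reading: at 300 min the same flask holds 0% of single product. Warmth on the conversion of starting material and reagent is a part of the reason for west's lead: without that step's temperature dependence, west minus south-east goes from 24 percentage points to −18 points. West reaches 87.4% of its ceiling and ends with 5.48 × 10⁻⁴ M of reagent, against 0.00481 M in south-east. East, over its warm 10.0 min, makes 1.51 mM min⁻¹, above the feed rate, while its reagent falls from 0.00417 M to 4.23 × 10⁻⁴ M.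

The earlier runs and the new flask were computed for substances that don't exist, noise included.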